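From 3.00 min to 15.0 min the ratio of isomer of the product to target in this flask holds flat within the scatter at 1.41, a share of 58.5%, and that ratio is what I hand over. The solid substrate went in undissolved and both products read level by 3.00 min, so leave the flask closed and stirred, and do not carry that late ratio back to its first seconds.

- noon: solid substrate 0.50 mM; the very flask that is asked about, followed so far
- flask: solid substrate 0.50 mM; time 30 min

- noon (time / min: isomer of the product / %, target / %): 1.33: 47.1, 35.3; 2.00: 55.1, 39.8; 3.00: 56.4, 39.8; 5.00: 56.1, 39.5; 10.0: 56.3, 40.3; 15.0: 55.8, 39.7

(scatter of a reading: 0.5 percentage points)

- solid substrate is a solid; its amount is given per volume of the solution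
- at the start none of the solid substrate is in solution

1. share of isomer of the product in isomer of the product plus target at 5.0 s
2. share of isomer of the product in isomer of the product plus target at 1.5 min
3. share of isomer of the product in isomer of the product plus target at 30 min
4. which of isomer of the product and target there is more of at 30 min

At 1.33 min the ratio reads 1.33, lower than the plateau. I assume that both products rise with age and that the isomer of the product trails by a fixed time, so the ratio is the plateau times one minus lag over age. This gives the lag, the time by which its rise trails the target's (an induction period), as 4.28 s, a rough reading. Counted in lags, 5.0 s is an age of 1.17, 1.5 min of 21.0 and 30 min of 421. So I expect the plateau share at 30 min, nearly that at 1.5 min, and the target ahead at 5.0 s, with the two level at 14.7 s.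

The forecast gives 57%, 57.7% and 58.4%, with isomer of the product ahead at 30 min, and says of the earliest value that it is “an extrapolation, so it is quite uncertain”.

The flask gives 42.4%, 58.1% and 58.5%, with 56.1% isomer of the product against 39.8% target at 30.0 min.

    other conformer ⇌ third conformer (K = 0.0800, k = 0.0330 /s)
    third conformer → third product (k = 0.0140 /s)
    starting material + target → side product (k = 15.0 /M/s)
    starting material ⇌ other conformer (K = 0.570, k = 0.0510 /s)
    solid substrate ⇌ starting material, rate k5*(cs5 - [starting material]) while solid is left; crystals form when [starting material] > cs5 (solubility = 0.120 mM, k = 0.130 /s)
    starting material → target (k = 0.0320 /s)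
    other conformer → isomer of the product (k = 0.480 /s)

The two products stand level at 9.98 s, earlier than my 14.7 s. The neighbouring flask is charged with 0.85 mM of solid substrate; if the lag holds at that charge, its ages in lags are the same as here, so I again expect a low share at 5.0 s and the plateau share at 30 min. That neighbouring flask gives 42.4% at 5.0 s, lower than its 59.3% at 30 min.

The data are calculated from invented constants.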